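The pyran ring of the 2H-chromene is disconnected at C2–C3 and C4–C4a. With O1–C2 already in place, the O-aryl oxocarbenium ion ArO+=CMe2 (a cationic 2-oxadiene) is annulated with ethyl vinyl ether as an acetylene equivalent in an oxa-Povarov formal [4+2] reaction; loss of ethanol then unveils C3=C4 in the same flask. The step exploits the aryl ether O1–C8a of the benzene ring: C8 is blocked by OMe, so C4a, flanked by O1 and the C5 oxygen, is the only ortho carbon that can close the ring. The precursor is an aryl isopropenyl ether, made from an aryl acetate with Cp2TiMe2. Borylation and Suzuki coupling with a 3-iodochromone complete the isoflavone.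

Key step: step 5

Remark: the target is achiral; chromene numbering (O1, C2, C3, C4, C4a, C5 to C8, C8a) is used throughout, and 2-bromo-5-hydroxy-4-methoxybenzaldehyde and 2,4-dihydroxyacetophenone are taken as commercial.

Step 1
Reactants: 1 2-bromo-5-hydroxy-4-methoxybenzaldehyde
Product: 2 4-bromo-5-formyl-2-methoxyphenyl acetate
Conditions: Ac2O, Et3N, DMAP (cat.), CH2Cl2, 0 °C to rt
Reagents that add atoms: acetic anhydride, CC(=O)OC(C)=O
Why: Nucleophilic-catalysed O-acylation of the phenol; the acetate masks the future O1 during the oxidation and is later the source of the isopropenyl ether.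

Step 2
Reactants: 2 4-bromo-5-formyl-2-methoxyphenyl acetate
Product: 4 4-bromo-5-hydroxy-2-methoxyphenyl acetate, via aryl formate 3 (not isolated)
Conditions: mCPBA, CH2Cl2, rt; then MeOH, Et3N (0.2 equiv), 0 °C, short
Reagents that add atoms: mCPBA, OOC(=O)c1cccc(Cl)c1
Why: Baeyer–Villiger (Dakin-type) oxidation in which the aryl group, para to OMe, migrates to give formate 3, whose methanolysis should be far faster than that of the aryl acetate.

Step 3
Reactants: 4 4-bromo-5-hydroxy-2-methoxyphenyl acetate
Product: 5 4-bromo-5-[(tert-butyldimethylsilyl)oxy]-2-methoxyphenyl acetate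
Conditions: TBSCl, imidazole, DMF, rt
Reagents that add atoms: tert-butyldimethylsilyl chloride, CC(C)(C)[Si](C)(C)Cl
Why: Imidazole-promoted silylation of the free phenol gives a non-acetal protecting group that should survive the Lewis acid of step 5, and the mild base should leave the acetate alone.

Step 4
Reactants: 5 4-bromo-5-[(tert-butyldimethylsilyl)oxy]-2-methoxyphenyl acetate
Product: 6 {2-bromo-4-methoxy-5-[(prop-1-en-2-yl)oxy]phenoxy}(tert-butyl)dimethylsilane
Conditions: Cp2TiMe2 (2.5 equiv), toluene, 70 °C, dark; filtration through basic alumina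
Reagents that add atoms: dimethyltitanocene Cp2TiMe2, C[Ti](C)(C1C=CC=C1)C1C=CC=C1
Why: Petasis methylenation: Cp2TiMe2 loses methane to give Cp2Ti=CH2, which turns the ester C=O into C=CH2 through an oxatitanacyclobutane, while the aryl bromide and silyl ether are inert to this non-basic reagent.

Step 5
Reactants: 6 {2-bromo-4-methoxy-5-[(prop-1-en-2-yl)oxy]phenoxy}(tert-butyl)dimethylsilane
Product: 9 tert-butyl[(6-bromo-8-methoxy-2,2-dimethyl-2H-chromen-5-yl)oxy]dimethylsilane, via chloro ether 7 (not isolated), via 4-ethoxychroman 8 (not isolated)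
Conditions: HCl (1.0 equiv, 2 M in Et2O), CH2Cl2, −78 °C; then 2,6-di-tert-butyl-4-methylpyridine (1.3 equiv), ethyl vinyl ether (1.5 equiv), SnCl4 (1.2 equiv), −78 to 0 °C; Et3N quench
Reagents that add atoms: ethyl vinyl ether, C=COCC
Why: HCl adds in the Markovnikov sense to the enol ether to give 7, which SnCl4 ionises to ArO+=CMe2; the CH2 carbon of ethyl vinyl ether attacks this ion (C2–C3 bond), the new ethoxycarbenium ion is trapped at once by the ortho carbon C4a (C4–C4a bond) to give 8, and on warming SnCl4 ionises the doubly ortho-oxygenated benzylic ether so that E1 loss of ethanol leaves C3=C4. The closest known reaction type is the oxa-Povarov reaction (formal [4+2] cycloaddition of cationic aryl 2-oxadienes with alkenes), followed by the alcohol elimination familiar from Povarov adducts of vinyl ethers. The pyran ring closes by an intramolecular Friedel–Crafts alkylation through a six-membered transition state, 6-exo-trig at the ethoxycarbenium carbon, whose C=O+ bond stays outside the new ring. The C4 stereocentre of 8 forms as a racemate without control and is erased by the elimination, so no stereocentre has to be set. The step needs regioselective closure and the uptake of only one vinyl ether unit: C4a is the only free position ortho to O1 (C8 carries OMe) and is activated by O1 and the C5 silyloxy group, so ring closure should outrun chain growth. Converting all of 6 to 7 beforehand prevents self-condensation of the enol ether, and the hindered pyridine takes up the HCl released so that the vinyl ether is not protonated.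

Step 6
Reactants: 9 tert-butyl[(6-bromo-8-methoxy-2,2-dimethyl-2H-chromen-5-yl)oxy]dimethylsilane
Product: 10 tert-butyl{[8-methoxy-2,2-dimethyl-6-(4,4,5,5-tetramethyl-1,3,2-dioxaborolan-2-yl)-2H-chromen-5-yl]oxy}dimethylsilane
Conditions: B2pin2, Pd(dppf)Cl2 (5 mol%), KOAc, dioxane, 90 °C
Reagents that add atoms: bis(pinacolato)diboron, CC1(C)OB(OC1(C)C)B1OC(C)(C)C(C)(C)O1
Why: Miyaura borylation: oxidative addition of the C–Br bond to zerovalent palladium, acetate-assisted transmetalation with B2pin2 and reductive elimination, under conditions that should spare the chromene alkene and the silyl ether.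

Step 7
Reactants: 11 2,4-dihydroxyacetophenone
Product: 12 1-[2-hydroxy-4-(methoxymethoxy)phenyl]ethan-1-one
Conditions: MOMCl (1.1 equiv), K2CO3, acetone, 0 °C to rt
Reagents that add atoms: chloromethyl methyl ether, COCCl
Why: Williamson-type O-alkylation that should be selective for the 4-OH, because the 2-OH is held in a hydrogen bond to the ketone and is much less nucleophilic.

Step 8
Reactants: 12 1-[2-hydroxy-4-(methoxymethoxy)phenyl]ethan-1-one
Product: 13 (E)-3-(dimethylamino)-1-[2-hydroxy-4-(methoxymethoxy)phenyl]prop-2-en-1-one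
Conditions: DMF-DMA, toluene, 90 °C
Reagents that add atoms: N,N-dimethylformamide dimethyl acetal, COC(OC)N(C)C
Why: Condensation of the methyl ketone with the amide acetal gives the push-pull enaminone as the thermodynamically favoured E isomer, with loss of two molecules of methanol.

Step 9
Reactants: 13 (E)-3-(dimethylamino)-1-[2-hydroxy-4-(methoxymethoxy)phenyl]prop-2-en-1-one
Product: 14 3-iodo-7-(methoxymethoxy)-4H-chromen-4-one
Conditions: I2, CHCl3, pyridine, rt
Reagents that add atoms: iodine, II
Why: Iodine-mediated enaminone cyclisation: alpha-iodination of the enaminone, attack of the phenol oxygen at the iminium carbon and loss of dimethylamine give the 3-iodochromone.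

Step 10
Reactants: 10 tert-butyl{[8-methoxy-2,2-dimethyl-6-(4,4,5,5-tetramethyl-1,3,2-dioxaborolan-2-yl)-2H-chromen-5-yl]oxy}dimethylsilane, 14 3-iodo-7-(methoxymethoxy)-4H-chromen-4-one
Product: 15 3-{5-[(tert-butyldimethylsilyl)oxy]-8-methoxy-2,2-dimethyl-2H-chromen-6-yl}-7-(methoxymethoxy)-4H-chromen-4-one
Conditions: Pd(dppf)Cl2 (5 mol%), K3PO4, dioxane/H2O (9:1), 70 °C
Reagents that add atoms: none
Why: Suzuki–Miyaura coupling of the activated vinylogous C–I bond of the 3-iodochromone with the aryl boronate forms the isoflavone C3–aryl bond under base mild enough for the chromone ring.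

Step 11
Reactants: 15 3-{5-[(tert-butyldimethylsilyl)oxy]-8-methoxy-2,2-dimethyl-2H-chromen-6-yl}-7-(methoxymethoxy)-4H-chromen-4-one
Product: 17 7-hydroxy-3-(5-hydroxy-8-methoxy-2,2-dimethyl-2H-chromen-6-yl)-4H-chromen-4-one, via mono-MOM isoflavone 16 (not isolated)
Conditions: Bu4NF (1.2 equiv), THF, 0 °C; then 3 M aq. HCl, MeOH, 50 °C
Reagents that add atoms: none
Why: Fluoride cleaves the aryl silyl ether and acid-catalysed acetal exchange with methanol then removes the MOM group, conditions under which 2,2-dimethylchromenes and chromones should persist.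

Compound list
1 | 2-bromo-5-hydroxy-4-methoxybenzaldehyde | COc1cc(Br)c(C=O)cc1O | starting material
2 | 4-bromo-5-formyl-2-methoxyphenyl acetate | COc1cc(Br)c(C=O)cc1OC(C)=O | intermediate
3 | 4-bromo-5-(formyloxy)-2-methoxyphenyl acetate | COc1cc(Br)c(OC=O)cc1OC(C)=O | intermediate (not isolated)
4 | 4-bromo-5-hydroxy-2-methoxyphenyl acetate | COc1cc(Br)c(O)cc1OC(C)=O | intermediate
5 | 4-bromo-5-[(tert-butyldimethylsilyl)oxy]-2-methoxyphenyl acetate | COc1cc(Br)c(O[Si](C)(C)C(C)(C)C)cc1OC(C)=O | intermediate
6 | {2-bromo-4-methoxy-5-[(prop-1-en-2-yl)oxy]phenoxy}(tert-butyl)dimethylsilane | COc1cc(Br)c(O[Si](C)(C)C(C)(C)C)cc1OC(C)=C | intermediate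
7 | {2-bromo-5-[(2-chloropropan-2-yl)oxy]-4-methoxyphenoxy}(tert-butyl)dimethylsilane | COc1cc(Br)c(O[Si](C)(C)C(C)(C)C)cc1OC(C)(C)Cl | intermediate (not isolated)
8 | tert-butyl[(6-bromo-4-ethoxy-8-methoxy-2,2-dimethyl-3,4-dihydro-2H-chromen-5-yl)oxy]dimethylsilane (racemic) | CCOC1CC(C)(C)Oc2c(OC)cc(Br)c(O[Si](C)(C)C(C)(C)C)c12 | intermediate (not isolated)
9 | tert-butyl[(6-bromo-8-methoxy-2,2-dimethyl-2H-chromen-5-yl)oxy]dimethylsilane | COc1cc(Br)c(O[Si](C)(C)C(C)(C)C)c2c1OC(C)(C)C=C2 | intermediate
10 | tert-butyl{[8-methoxy-2,2-dimethyl-6-(4,4,5,5-tetramethyl-1,3,2-dioxaborolan-2-yl)-2H-chromen-5-yl]oxy}dimethylsilane | COc1cc(B2OC(C)(C)C(C)(C)O2)c(O[Si](C)(C)C(C)(C)C)c2c1OC(C)(C)C=C2 | intermediate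
11 | 2,4-dihydroxyacetophenone | CC(=O)c1ccc(O)cc1O | starting material
12 | 1-[2-hydroxy-4-(methoxymethoxy)phenyl]ethan-1-one | CC(=O)c1ccc(OCOC)cc1O | intermediate
13 | (E)-3-(dimethylamino)-1-[2-hydroxy-4-(methoxymethoxy)phenyl]prop-2-en-1-one | CN(C)/C=C/C(=O)c1ccc(OCOC)cc1O | intermediate
14 | 3-iodo-7-(methoxymethoxy)-4H-chromen-4-one | COCOc1ccc2c(c1)occ(I)c2=O | intermediate
15 | 3-{5-[(tert-butyldimethylsilyl)oxy]-8-methoxy-2,2-dimethyl-2H-chromen-6-yl}-7-(methoxymethoxy)-4H-chromen-4-one | COc1cc(-c2coc3cc(OCOC)ccc3c2=O)c(O[Si](C)(C)C(C)(C)C)c2c1OC(C)(C)C=C2 | intermediate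
16 | 3-(5-hydroxy-8-methoxy-2,2-dimethyl-2H-chromen-6-yl)-7-(methoxymethoxy)-4H-chromen-4-one | COc1cc(-c2coc3cc(OCOC)ccc3c2=O)c(O)c2c1OC(C)(C)C=C2 | intermediate (not isolated)
17 | 7-hydroxy-3-(5-hydroxy-8-methoxy-2,2-dimethyl-2H-chromen-6-yl)-4H-chromen-4-one | COc1cc(-c2coc3cc(O)ccc3c2=O)c(O)c2c1OC(C)(C)C=C2 | target

Total step count: 11
Longest linear sequence: 8 steps (steps 1 to 6, then 10 and 11)

Steps most likely to fail

Step 5. Cationic oligomerisation of the vinyl ether could compete with ring closure, and the electron-rich chromene could be alkylated or dimerised by cations while ethanol is being eliminated in the acidic medium. The fallback sets out from 6 and comes back at 9. The same chloro ether 7 is ionised with SnCl4 at −78 °C in the presence of phenyl vinyl sulfide, which should form the same two bonds in one operation through a thionium ion and stop at tert-butyl{[6-bromo-8-methoxy-2,2-dimethyl-4-(phenylsulfanyl)-3,4-dihydro-2H-chromen-5-yl]oxy}dimethylsilane F1, quenched cold with Et3N. Oxidation with mCPBA at −78 °C should give the sulfoxide tert-butyl{[6-bromo-8-methoxy-2,2-dimethyl-4-(phenylsulfinyl)-3,4-dihydro-2H-chromen-5-yl]oxy}dimethylsilane F2. Heating F2 in toluene at 110 °C over NaHCO3 should bring about thermal syn-elimination of benzenesulfenic acid to give 9, so the alkene is formed under neutral conditions.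

Step 4. The titanium adduct of the aryl ester could expel the aryloxide (acyl cleavage back to the phenol) in place of olefination, and the enol ether could hydrolyse during isolation. The fallback sets out from 5 and comes back at 6. Aminolysis of the acetate with pyrrolidine (CH2Cl2, 0 °C) should give 4-bromo-5-[(tert-butyldimethylsilyl)oxy]-2-methoxyphenol F3 without touching the silyl ether. Chan–Lam O-alkenylation of F3 with isopropenylboronic acid pinacol ester (Cu(OAc)2, pyridine, 4 Å molecular sieves, O2, CH2Cl2, rt) should then deliver 6.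

Step 6. Oxidative addition at the hindered, electron-rich C–Br bond next to the silyloxy group could be slow, with protodebromination taking over. The fallback sets out from 9 and comes back at 15. n-BuLi is added at −78 °C to a THF solution of 9 and B(OiPr)3, so that the aryllithium [5-(tert-butyldimethylsilyloxy)-8-methoxy-2,2-dimethyl-2H-chromen-6-yl]lithium F4 is trapped as it forms, before the silyl group can migrate from oxygen to carbon. Mild acidic work-up should give {5-[(tert-butyldimethylsilyl)oxy]-8-methoxy-2,2-dimethyl-2H-chromen-6-yl}boronic acid F5, which takes the place of 10 in the coupling of step 10 to give 15.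

Further compounds
F1 | step 5 | tert-butyl{[6-bromo-8-methoxy-2,2-dimethyl-4-(phenylsulfanyl)-3,4-dihydro-2H-chromen-5-yl]oxy}dimethylsilane (racemic) | COc1cc(Br)c(O[Si](C)(C)C(C)(C)C)c2c1OC(C)(C)CC2Sc1ccccc1
F2 | step 5 | tert-butyl{[6-bromo-8-methoxy-2,2-dimethyl-4-(phenylsulfinyl)-3,4-dihydro-2H-chromen-5-yl]oxy}dimethylsilane (mixture of diastereomers) | COc1cc(Br)c(O[Si](C)(C)C(C)(C)C)c2c1OC(C)(C)CC2S(=O)c1ccccc1
F3 | step 4 | 4-bromo-5-[(tert-butyldimethylsilyl)oxy]-2-methoxyphenol | COc1cc(Br)c(O[Si](C)(C)C(C)(C)C)cc1O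
F4 | step 6 | [5-(tert-butyldimethylsilyloxy)-8-methoxy-2,2-dimethyl-2H-chromen-6-yl]lithium | [Li]c1cc(OC)c2OC(C)(C)C=Cc2c1O[Si](C)(C)C(C)(C)C
F5 | step 6 | {5-[(tert-butyldimethylsilyl)oxy]-8-methoxy-2,2-dimethyl-2H-chromen-6-yl}boronic acid | COc1cc(B(O)O)c(O[Si](C)(C)C(C)(C)C)c2c1OC(C)(C)C=C2
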